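## The problem

The target 37 is a germacrane-type dilactone. Numbering used throughout: carbocycle C1–C10; C3 carries the isobutyrate; C4=C5–C6 is shared with a butenolide (carbonyl C15, ring oxygen on C6); C7 carries C11(=C13H2)–C12(=O), whose ring oxygen sits on C8; C9=C10 carries the hydroxymethyl carbon C14.

A ten-membered ring must be built that holds a C4=C5 bond that is trans within the ring (forced by the bridging butenolide) and a C9=C10 bond with C8 and C1 cis, and both γ-lactones are fused to it. Direct C–C closure of such a ring is the weakest operation one could plan. Of the four stereocentres, C6, C7 and C8 are contiguous and can control one another (C8 directs C7 through allylic strain; alkene geometry fixes C6 relative to C7). C3 is insulated from this triad by the sp2 carbons C4 and C5 and has to be set independently by a reagent. The α-methylene lactone, the butenolide, the isobutyrate and the free allylic C14 hydroxyl survive neither organolithiums nor aluminium hydrides nor alkoxide bases, so all of them must appear after such steps. The enabling feature is the C6 carbinol lying between the C4–C5 unsaturation and a C7 that bears a 2-propenyl unit (C11, C13, C12). This is the product pattern of the [2,3]-shift of a propargyl allyl ether, with C6–C7 as the new bond. If that ether is part of a 13-membered ring the shift contracts it to the ten-membered carbocycle, and the alkyne left at C4≡C5 is the handle for the butenolide.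

## Retrosynthesis

**End game (37 ← 36 ← 33 ← 32 ← 31 ← 30).** The Si–O bond at C14, the C12–O8 lactone bond (with the C12 oxidation level) and the C3 ester are cut. The α-methylene lactone is cut rather than carried because it cannot pass the lithiation and hydride steps; as diol 33 it is masked by two 4-methoxybenzyl (PMB) ethers that fall in one oxidative step. A PMB group on O8 is preferred to an acetal because its removal needs no acid next to the allylic C8–O bond. The forward reaction asks for oxidation of a primary allylic alcohol in the presence of a secondary one. C3 is acylated (31 → 32) while O14 is still silylated, which requires a TBS ether at C3 that is more acid-labile than the TBDPS ether at C14.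

**Butenolide (30 ← 29 ← 27).** C4–C15 and C15–O6 are cut by a carbonylative lactonisation of vinyl iodide 29, and the C4–I and C5–H bonds by hydroxyl-directed trans-hydroalumination of cyclodecynol 27. Against a cut of C4=C5 (metathesis), this sequence builds the trans ring alkene from an unstrained cycloalkyne and uses the C6 hydroxyl twice, as director and as lactone oxygen. The forward reactions must put iodine on C4, cis to C6.

**Ring contraction (27 ← 25).** C6–C7 is cut and O6 is reconnected to C13, giving the 13-membered propargyl allyl ether 25. This removes the medium ring and two stereocentres at once; 25 has only C3 and C8 as stereocentres and an ordinary macrocyclic ether linkage. The forward [2,3]-Wittig shift must lithiate C6 selectively and translate the cis C13/C8 alkene geometry and the C8 configuration into C6 and C7.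

**Macrocycle (25 ← 24 ← 23 ← 21).** The O–C13 bond is cut (Williamson closure of the C6 propargylic alkoxide onto the C13 allylic chloride). A palladium allyl route is avoided because the allyl terminus would lose the C7=C11 geometry, and the reverse polarity would place an alkoxide beside a propargylic halide. Seco alcohol 21 is acyclic, and the forward closure only has to outrun oligomerisation.

**C7=C11 unit (21 ← 20 ← 19 ← 17).** C11–C13 is cut (Stille hydroxymethylation) and the C11–I bond is traced to directed trans-hydroalumination of the C7≡C11 alkyne of 17. This fixes C13 cis to C8 without any olefination stereochemistry problem; an enoate olefination would have to deliver the less favoured geometry. The forward step must reduce only the alkyne next to the free hydroxyl.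

**C8 (17 ← 14 + 15).** C7–C8 is cut; catalytic asymmetric addition of alkyne 15 to enal 14 sets C8 by reagent control. The alternative C8–C9 cut would need a stereodefined trisubstituted vinyl metal.

**C9=C10 and C3 (14 ← 13 ← 4 + 11; 4 ← 2 ← 1; 11 ← 10 ← 9 ← 6 + 7; 6 and 15 ← 5).** C10–C1 is cut (B-alkyl Suzuki–Miyaura coupling of iodide 4 with the borane of enyne 11). The same hydroalumination–iodination that is used twice later gives 4 from 2-butyne-1,4-diol 1 with C14 trans to C8. C3 comes from a resolved 1-en-4-yn-3-ol (10) made from propargyl alcohol 5 and acrolein 7. All starting materials are C3 or C4 commodity chemicals.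

## Roads not taken

**Alternative 1:** Chiral-pool entry from levoglucosenone. The cut isolates C5–C9 as a lactone. The forward key step is a Baeyer–Villiger oxidation of the bicyclic ketone A1 with aqueous H2O2, which inserts oxygen between the ketone and the acetal carbon, loses formic acid and relactonises to the all-trans lactone A2. Its merit is real: the C6/C7/C8 triad would come with absolute control from a cheap bicyclic template in very few steps. This is more secure than the chosen plan, which relies on one catalytic asymmetric addition and on transition-state organisation in the shift. Its weak points for this target are that A2 solves none of the ring problem. The isopropenyl group lacks the C12 oxygen, so a late allylic oxidation among several allylic sites is needed. C9 is a carbonyl that must become the C9=C10 alkene with defined geometry. The ten-membered ring still has to be closed by a direct medium-ring reaction. Against the better triad control of A2, the chosen plan sets a single operation that makes the ring, C6–C7 and the butenolide handle together.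

**Alternative 2:** Late metathesis. The cut is C4=C5. In the forward key step the second-generation Grubbs catalyst joins the C6 vinyl group and the C4 acrylate methylene of the 11-membered macrolactone A3, giving the triethylsilyl ether A4, one deprotection from the target. In end-game economy this road is better than the chosen one: no hydride or carbonylation steps follow ring formation and the ester and both lactones are already in place. Its weak points are that A3 is itself a medium-ring lactone of a hindered acrylic acid, so the ring problem is moved rather than removed. The catalyst must engage a 1,1-disubstituted electron-poor alkene while a second one (C11=C13) is present, and strain from the trans ring alkene develops in the ring-closing event. The chosen plan answers with a ring-forming step that has close precedent for this bicyclic motif and with stereocentres that are set before the ring exists.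

**Alternative 3:** Sulfonium ylide ring expansion. The cut is C1–C2. In the forward key step Rh2(OAc)4 turns diazoketone A5 into a carbenoid that is captured by the C9 phenyl sulfide; the [2,3]-shift of the nine-membered ylide gives the ten-membered ketone A6 with the C9=C10 alkene. Like the chosen plan it avoids end-to-end medium-ring C–C closure, and it is more convergent because both lactones enter before the ring is made. Its weak points are the entropically poor formation of a nine-membered ylide against cyclopropanation of two available methylene groups, and the lack of any element fixing the C9=C10 geometry. It also leaves two corrections on a molecule with two Michael acceptors: reductive removal of sulfur at C2 and a reagent-controlled reduction of the C3 ketone. The chosen plan has no such post-cyclisation repairs at C2 or C3, at the price of a longer protecting-group end game.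

Key step: step 17

## Route

Abbreviations: TBS = tert-butyldimethylsilyl, TES = triethylsilyl, TBDPS = tert-butyldiphenylsilyl, PMB = 4-methoxybenzyl. Locants C1–C15 are those defined above.

Assumption: in step 10 the (S,S)-enantiomer of ProPhenol is taken to deliver the alkynyl group to the Si face of the enal carbonyl (8R); if the sense is the reverse, its antipode is the ligand to use.

Assumption: in step 5 the lipase is taken to acetylate the (R)-alcohol, in line with the empirical size rule for secondary alcohols with the rod-like alkynyl arm as the large group.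

Step 1
Reactants: 1 2-butyne-1,4-diol
Product: 2 mono-TBDPS ether of 2-butyne-1,4-diol
Conditions: 1 (3 equiv), TBDPSCl (1 equiv), imidazole, THF–DMF, 0 °C → rt
Reagents that add atoms: tert-butyl(chloro)diphenylsilane, CC(C)(C)[Si](Cl)(c1ccccc1)c1ccccc1
Why: Statistical monosilylation of a symmetrical diol used in excess (imidazole-promoted silyl ether formation); the surplus diol is removed in the aqueous wash.

Step 2
Reactants: 2 mono-TBDPS ether of 2-butyne-1,4-diol
Product: 4 (Z)-4-(TBDPS-oxy)-3-iodobut-2-en-1-ol, via cyclic alkenylalanate 3 (not isolated)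
Conditions: NaAlH2(OCH2CH2OCH3)2, THF, 0 °C; then I2, −78 → 0 °C
Reagents that add atoms: iodine, II
Why: Hydroxyl-directed trans-hydroalumination of a propargylic alcohol delivers hydride to the proximal carbon and leaves aluminium on the distal carbon in a five-membered chelate, so iodinolysis with retention puts iodine on C10 cis to C8; the silyloxy group is a poor leaving group, which should suppress elimination to the allene at low temperature.

Step 3
Reactants: 5 propargyl alcohol
Product: 6 TES ether of propargyl alcohol
Conditions: TESCl, imidazole, CH2Cl2, 0 °C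
Reagents that add atoms: chlorotriethylsilane, CC[Si](Cl)(CC)CC
Why: Routine imidazole-promoted silylation of a primary alcohol.

Step 4
Reactants: 6 TES ether of propargyl alcohol; 7 acrolein
Product: 9 racemic 6-(TES-oxy)hex-1-en-4-yn-3-ol, via lithium acetylide 8 (not isolated)
Conditions: n-BuLi, THF, −78 °C; then 7, −78 °C
Reagents that add atoms: none
Why: Acetylide 1,2-addition to an enal; the hard lithium acetylide attacks the carbonyl of acrolein at low temperature.

Step 5
Reactants: 9 racemic 6-(TES-oxy)hex-1-en-4-yn-3-ol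
Product: 10 (3S)-6-(TES-oxy)hex-1-en-4-yn-3-ol
Conditions: Pseudomonas cepacia lipase (Amano PS), vinyl acetate, hexane, rt, run past half conversion
Reagents that add atoms: none
Why: Lipase-catalysed kinetic resolution by enantioselective acetylation, an established entry to 1-en-4-yn-3-ols; the (R)-alcohol should be acylated and the (S)-alcohol, which carries the C3 configuration of the target, recovered.

Step 6
Reactants: 10 (3S)-6-(TES-oxy)hex-1-en-4-yn-3-ol
Product: 11 (3S)-3-(TBS-oxy)-6-(TES-oxy)hex-1-en-4-yne
Conditions: TBSCl, imidazole, DMF, rt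
Reagents that add atoms: tert-butyl(chloro)dimethylsilane, CC(C)(C)[Si](C)(C)Cl
Why: Routine silylation; C3 is not touched.

Step 7
Reactants: 11 (3S)-3-(TBS-oxy)-6-(TES-oxy)hex-1-en-4-yne; 4 (Z)-4-(TBDPS-oxy)-3-iodobut-2-en-1-ol
Product: 13 (2E,6S)-allylic alcohol C8–C6, via B-alkyl-9-BBN 12 (not isolated)
Conditions: 9-BBN, THF, rt; then 4, PdCl2(dppf) (cat.), AsPh3, Cs2CO3, DMF–H2O, rt
Reagents that add atoms: none
Why: B-alkyl Suzuki–Miyaura coupling; 9-BBN hydroborates the terminal alkene at C1 far faster than the internal alkyne, and the alkylborane couples with the vinyl iodide with retention, so C1 ends cis to C8 and C14 trans to C8.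

Step 8
Reactants: 13 (2E,6S)-allylic alcohol C8–C6
Product: 14 (2E,6S)-enal
Conditions: MnO2, CH2Cl2, rt
Reagents that add atoms: none
Why: Selective allylic oxidation under neutral conditions, which should leave the alkene geometry and the silyl ethers intact.

Step 9
Reactants: 5 propargyl alcohol
Product: 15 PMB propargyl ether
Conditions: NaH, PMBCl, Bu4NI (cat.), THF, 0 °C → rt
Reagents that add atoms: 4-methoxybenzyl chloride, COc1ccc(CCl)cc1
Why: Williamson etherification of a primary alkoxide.

Step 10
Reactants: 14 (2E,6S)-enal; 15 PMB propargyl ether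
Product: 17 (3S,8R)-propargylic alcohol, via methylzinc acetylide 16 (not isolated)
Conditions: 15 (3 equiv), Me2Zn, (S,S)-ProPhenol (20 mol %), Ph3P=O (40 mol %), toluene, 0 °C
Reagents that add atoms: none
Why: Zinc–ProPhenol catalysed asymmetric alkynylation, for which α,β-unsaturated aldehydes are the best substrate class; the dinuclear zinc catalyst sets C8 by reagent control (Si-face addition gives 8R) and only 1,2-addition is expected.

Step 11
Reactants: 17 (3S,8R)-propargylic alcohol
Product: 19 (3S,8R)-C11 vinyl iodide, via cyclic alkenylalanate 18 (not isolated)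
Conditions: NaAlH2(OCH2CH2OCH3)2, THF, −20 → 0 °C; then I2, −78 °C
Reagents that add atoms: iodine, II
Why: Directed trans-hydroalumination–iodination as in step 2; hydride is delivered only within the C8 alkoxide complex, so the C4≡C5 alkyne flanked by ethers should stay, and iodine arrives on C11 cis to C8, which places C12 trans to C8.

Step 12
Reactants: 19 (3S,8R)-C11 vinyl iodide
Product: 20 (3S,8R)-bis-PMB vinyl iodide
Conditions: NaH, PMBCl, Bu4NI (cat.), DMF, 0 °C
Reagents that add atoms: 4-methoxybenzyl chloride, COc1ccc(CCl)cc1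
Why: Williamson benzylation under basic conditions, chosen so that the doubly allylic C8 carbinol is never exposed to acid.

Step 13
Reactants: 20 (3S,8R)-bis-PMB vinyl iodide
Product: 21 (3S,8R)-C13 allylic alcohol
Conditions: Bu3SnCH2OH, Pd(PPh3)4 (cat.), 1,4-dioxane, 90 °C
Reagents that add atoms: (tributylstannyl)methanol, CCCC[Sn](CCCC)(CCCC)CO
Why: Stille hydroxymethylation of a vinyl iodide with retention of geometry installs C13 cis to C8; ethers and the internal alkyne are inert to zerovalent palladium.

Step 14
Reactants: 21 (3S,8R)-C13 allylic alcohol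
Product: 23 (3S,8R)-C13 allylic chloride, via allylic mesylate 22 (not isolated)
Conditions: MsCl, 2,4,6-collidine, LiCl, DMF, 0 °C
Reagents that add atoms: lithium chloride, [Li+].[Cl-]
Why: One-pot mesylation and chloride displacement; SN2 at the primary allylic carbon keeps the alkene geometry.

Step 15
Reactants: 23 (3S,8R)-C13 allylic chloride
Product: 24 (3S,8R)-chloro propargylic alcohol
Conditions: PPTS (cat.), MeOH–CH2Cl2, 0 °C
Reagents that add atoms: none
Why: Acid-catalysed methanolysis of the primary TES ether, which is orders of magnitude faster than that of the secondary TBS and primary TBDPS ethers; the weak acid should not ionise the C8 ether.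

Step 16
Reactants: 24 (3S,8R)-chloro propargylic alcohol
Product: 25 (3S,8R)-13-membered propargyl allyl ether
Conditions: NaH, Bu4NI (cat.), THF, 0.002 M, slow addition, 50 °C
Reagents that add atoms: none
Why: Intramolecular Williamson etherification at high dilution; the C6 propargylic alkoxide displaces the primary allylic chloride (SN2) to close the 13-membered ring, helped by the rigid alkyne and two cis alkenes; no stereocentre is touched.

Step 17
Reactants: 25 (3S,8R)-13-membered propargyl allyl ether
Product: 27 (3S,6S,7R,8R)-cyclodec-9-en-4-yn-6-ol, via C6-lithiated ether 26 (not isolated)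
Conditions: n-BuLi, THF–hexane, −78 → −30 °C
Reagents that add atoms: none
Why: n-BuLi removes a propargylic, oxygen-bearing hydrogen at C6 (26); the carbanion attacks C7 through a five-membered envelope transition state while the C13–O bond breaks, so C6–C7 forms, C11=C13 becomes the exocyclic methylene and the ether oxygen becomes the C6 alkoxide ([2,3]-Wittig rearrangement). The closest known reaction type is the [2,3]-Wittig ring contraction of 13-membered propargylic allylic ethers to 2-(propen-2-yl)cyclodecynols. The ten-membered carbocycle closes by contraction of the existing 13-membered ring (a transannular C6–C7 bond), not by an end-to-end cyclisation. C7 is controlled by C8: allylic 1,3-strain with the C13 methylene holds the C8–H bond in the alkene plane, which puts the ring chain (C9) on one face and the PMB ether on the other, and the tethered carbanion can reach C7 only from the face that carries C9. C6 is controlled by the cis C13/C8 alkene geometry together with the linear C6–C5≡C4–C3 unit, which can span to C3 only with the alkynyl arm exo on the envelope; this puts the C6 oxygen and the C7 propenyl unit cis on the new ring, the same syn outcome that cis-allyl propargyl ethers give in open-chain cases. The step needs lithiation at C6 rather than at C13, the benzylic methylenes, C3–H or C8–H; C6 is the only propargylic CH2 and the kinetically most acidic site at −78 °C. The [1,2]-shift is held back by keeping the temperature at or below −30 °C.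

Step 18
Reactants: 27 (3S,6S,7R,8R)-cyclodec-9-en-4-yn-6-ol
Product: 29 (3S,6S,7R,8R)-C4 vinyl iodide, via cyclic alkenylalanate 28 (not isolated)
Conditions: NaAlH2(OCH2CH2OCH3)2, THF, 0 °C; then I2, −78 °C
Reagents that add atoms: iodine, II
Why: Directed trans-hydroalumination–iodination of the C6 propargylic alcohol; hydride goes to C5 and iodine to C4 cis to C6, which creates the C4=C5 bond that is trans within the ring.

Step 19
Reactants: 29 (3S,6S,7R,8R)-C4 vinyl iodide
Product: 30 (3S,6R,7S,8R)-butenolide
Conditions: Pd(PPh3)4 (cat.), CO (1 atm), K2CO3, THF, 45 °C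
Reagents that add atoms: carbon monoxide, [C-]#[O+]
Why: Palladium-catalysed carbonylative lactonisation: oxidative addition to the C–I bond, CO insertion and capture of the acylpalladium by the cis C6 hydroxyl close the five-membered lactone with retention of alkene geometry.

Step 20
Reactants: 30 (3S,6R,7S,8R)-butenolide
Product: 31 (3S,6R,7S,8R)-C3 alcohol
Conditions: CSA (cat.), MeOH–CH2Cl2, 0 °C → rt
Reagents that add atoms: none
Why: Acid-catalysed methanolysis removes the secondary TBS ether, while the primary TBDPS ether is far more acid-stable and PMB ethers and the lactone are inert.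

Step 21
Reactants: 31 (3S,6R,7S,8R)-C3 alcohol
Product: 32 (3S,6R,7S,8R)-C3 isobutyrate
Conditions: (i-PrCO)2O, Et3N, DMAP (cat.), CH2Cl2, 0 °C → rt
Reagents that add atoms: isobutyric anhydride, CC(C)C(=O)OC(=O)C(C)C
Why: DMAP-catalysed acyl transfer to the only free hydroxyl; no stereocentre is involved.

Step 22
Reactants: 32 (3S,6R,7S,8R)-C3 isobutyrate
Product: 33 (3S,6R,7S,8R)-C8,C12 diol
Conditions: DDQ, CH2Cl2–pH 7 buffer, 0 °C
Reagents that add atoms: none
Why: Oxidative cleavage of both PMB ethers (hydride abstraction, hydrolysis of the oxocarbenium ion); silyl ether, ester and lactone are inert and buffered water disfavours acetal formation.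

Step 23
Reactants: 33 (3S,6R,7S,8R)-C8,C12 diol
Product: 36 (3S,6R,7S,8R)-dilactone TBDPS ether, via hydroxy enal 34 (not isolated), via lactol 35 (not isolated)
Conditions: TEMPO (cat.), PhI(OAc)2, CH2Cl2, rt
Reagents that add atoms: none
Why: Oxoammonium oxidation is selective for the primary allylic alcohol; the enal closes onto the C8 hydroxyl and the lactol is oxidised on to the α-methylene lactone, which removes the secondary alcohol from competing oxidation.

Step 24
Reactants: 36 (3S,6R,7S,8R)-dilactone TBDPS ether
Product: 37 target dilactone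
Conditions: HF·pyridine, pyridine, THF, 0 °C → rt
Reagents that add atoms: none
Why: Desilylation with buffered hydrogen fluoride avoids basic fluoride, which could trigger acyl migration or conjugate addition to the α-methylene lactone.

## Compound list

1 | 2-butyne-1,4-diol | OCC#CCO | starting material
2 | 4-[(tert-butyldiphenylsilyl)oxy]but-2-yn-1-ol | OCC#CCO[Si](c1ccccc1)(c1ccccc1)C(C)(C)C | intermediate
3 | sodium cyclic alkenylalanate from 2 (five-membered O–Al–C10 chelate, two 2-methoxyethoxy ligands on aluminium) | COCCO[Al-]1(OCCOC)OCC=C1CO[Si](c2ccccc2)(c2ccccc2)C(C)(C)C.[Na+] | intermediate (not isolated)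
4 | (Z)-4-[(tert-butyldiphenylsilyl)oxy]-3-iodobut-2-en-1-ol (C8–C9=C10(I)–C14, iodine cis to C8) | OC/C=C(\I)CO[Si](c1ccccc1)(c1ccccc1)C(C)(C)C | intermediate
5 | propargyl alcohol (prop-2-yn-1-ol) | C#CCO | starting material
6 | triethyl(prop-2-yn-1-yloxy)silane | C#CCO[Si](CC)(CC)CC | intermediate
7 | acrolein | C=CC=O | starting material
8 | lithium acetylide of 6 | [Li]C#CCO[Si](CC)(CC)CC | intermediate (not isolated)
9 | rac-6-[(triethylsilyl)oxy]hex-1-en-4-yn-3-ol | C=CC(O)C#CCO[Si](CC)(CC)CC | intermediate
10 | (3S)-6-[(triethylsilyl)oxy]hex-1-en-4-yn-3-ol | C=C[C@H](O)C#CCO[Si](CC)(CC)CC | intermediate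
11 | (3S)-3-[(tert-butyldimethylsilyl)oxy]-6-[(triethylsilyl)oxy]hex-1-en-4-yne | C=C[C@H](O[Si](C)(C)C(C)(C)C)C#CCO[Si](CC)(CC)CC | intermediate
12 | 9-[(3S)-3-(TBS-oxy)-6-(TES-oxy)hex-4-yn-1-yl]-9-borabicyclo[3.3.1]nonane | B1(C2CCCC1CCC2)CC[C@H](O[Si](C)(C)C(C)(C)C)C#CCO[Si](CC)(CC)CC | intermediate (not isolated)
13 | (2E,6S)-6-(TBS-oxy)-3-[(TBDPS-oxy)methyl]-9-(TES-oxy)non-2-en-7-yn-1-ol (C8 alcohol; C1 cis to C8) | OC/C=C(/CO[Si](c1ccccc1)(c1ccccc1)C(C)(C)C)CC[C@H](O[Si](C)(C)C(C)(C)C)C#CCO[Si](CC)(CC)CC | intermediate
14 | (2E,6S)-6-(TBS-oxy)-3-[(TBDPS-oxy)methyl]-9-(TES-oxy)non-2-en-7-ynal (C8 aldehyde) | O=C/C=C(/CO[Si](c1ccccc1)(c1ccccc1)C(C)(C)C)CC[C@H](O[Si](C)(C)C(C)(C)C)C#CCO[Si](CC)(CC)CC | intermediate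
15 | 1-methoxy-4-[(prop-2-yn-1-yloxy)methyl]benzene (PMB propargyl ether) | C#CCOCc1ccc(OC)cc1 | intermediate
16 | methylzinc acetylide of 15 | C[Zn]C#CCOCc1ccc(OC)cc1 | intermediate (not isolated)
17 | (4R,5E,9S)-9-(TBS-oxy)-6-[(TBDPS-oxy)methyl]-1-(PMB-oxy)-12-(TES-oxy)dodec-5-ene-2,10-diyn-4-ol (germacrane locants 3S,8R; C12–C11≡C7–C8(OH)) | COc1ccc(COCC#C[C@H](O)/C=C(/CO[Si](c2ccccc2)(c2ccccc2)C(C)(C)C)CC[C@H](O[Si](C)(C)C(C)(C)C)C#CCO[Si](CC)(CC)CC)cc1 | intermediate
18 | sodium cyclic alkenylalanate from 17 (five-membered O8–Al–C11 chelate) | COc1ccc(COCC2=C[C@@H](/C=C(/CO[Si](c3ccccc3)(c3ccccc3)C(C)(C)C)CC[C@H](O[Si](C)(C)C(C)(C)C)C#CCO[Si](CC)(CC)CC)O[Al-]2(OCCOC)OCCOC)cc1.[Na+] | intermediate (not isolated)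
19 | (2Z,4R,5E,9S)-9-(TBS-oxy)-6-[(TBDPS-oxy)methyl]-2-iodo-1-(PMB-oxy)-12-(TES-oxy)dodeca-2,5-dien-10-yn-4-ol (iodine on C11 cis to C8) | COc1ccc(COC/C(I)=C/[C@H](O)/C=C(/CO[Si](c2ccccc2)(c2ccccc2)C(C)(C)C)CC[C@H](O[Si](C)(C)C(C)(C)C)C#CCO[Si](CC)(CC)CC)cc1 | intermediate
20 | C8 PMB ether of 19 (3S,8R) | COc1ccc(COC/C(I)=C/[C@H](OCc2ccc(OC)cc2)/C=C(/CO[Si](c3ccccc3)(c3ccccc3)C(C)(C)C)CC[C@H](O[Si](C)(C)C(C)(C)C)C#CCO[Si](CC)(CC)CC)cc1 | intermediate
21 | (3S,8R)-seco allylic alcohol: 20 with iodine replaced by C13H2OH (C13 cis to C8, C12H2OPMB trans to C8) | COc1ccc(COC/C(CO)=C/[C@H](OCc2ccc(OC)cc2)/C=C(/CO[Si](c3ccccc3)(c3ccccc3)C(C)(C)C)CC[C@H](O[Si](C)(C)C(C)(C)C)C#CCO[Si](CC)(CC)CC)cc1 | intermediate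
22 | C13 methanesulfonate of 21 | COc1ccc(COC/C(COS(C)(=O)=O)=C/[C@H](OCc2ccc(OC)cc2)/C=C(/CO[Si](c3ccccc3)(c3ccccc3)C(C)(C)C)CC[C@H](O[Si](C)(C)C(C)(C)C)C#CCO[Si](CC)(CC)CC)cc1 | intermediate (not isolated)
23 | (3S,8R)-C13 allylic chloride with C6 TES ether | COc1ccc(COC/C(CCl)=C/[C@H](OCc2ccc(OC)cc2)/C=C(/CO[Si](c3ccccc3)(c3ccccc3)C(C)(C)C)CC[C@H](O[Si](C)(C)C(C)(C)C)C#CCO[Si](CC)(CC)CC)cc1 | intermediate
24 | (3S,8R)-C13 allylic chloride with free C6 propargylic hydroxyl | COc1ccc(COC/C(CCl)=C/[C@H](OCc2ccc(OC)cc2)/C=C(/CO[Si](c3ccccc3)(c3ccccc3)C(C)(C)C)CC[C@H](O[Si](C)(C)C(C)(C)C)C#CCO)cc1 | intermediate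
25 | (3S,8R)-13-membered propargyl allyl ether (ring C1–C2–C3–C4≡C5–C6–O–C13–C11=C7–C8–C9=C10; C3 OTBS, C8 OPMB, C12 OPMB, C14 OTBDPS; C13 cis to C8, C1 cis to C8) | C1C[C@H](O[Si](C)(C)C(C)(C)C)C#CCOC/C(COCc2ccc(OC)cc2)=C\[C@H](OCc2ccc(OC)cc2)/C=C1/CO[Si](c2ccccc2)(c2ccccc2)C(C)(C)C | intermediate
26 | C6-lithiated 25 (configurationally labile at C6) | C1C[C@H](O[Si](C)(C)C(C)(C)C)C#CC([Li])OC/C(COCc2ccc(OC)cc2)=C\[C@H](OCc2ccc(OC)cc2)/C=C1/CO[Si](c2ccccc2)(c2ccccc2)C(C)(C)C | intermediate (not isolated)
27 | (3S,6S,7R,8R)-cyclodec-9-en-4-yn-6-ol: C3 OTBS, C6 OH, C7 3-(PMB-oxy)prop-1-en-2-yl, C8 OPMB, C10 CH2OTBDPS; C6 O and C7 side chain cis, C8 O trans to the C7 side chain | COc1ccc(CO[C@@H]2/C=C(/CO[Si](c3ccccc3)(c3ccccc3)C(C)(C)C)CC[C@H](O[Si](C)(C)C(C)(C)C)C#C[C@@H](O)[C@H]2C(=C)COCc2ccc(OC)cc2)cc1 | intermediate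
28 | sodium cyclic alkenylalanate from 27 (five-membered O6–Al–C4 chelate) | COc1ccc(CO[C@@H]2/C=C(/CO[Si](c3ccccc3)(c3ccccc3)C(C)(C)C)CC[C@H](O[Si](C)(C)C(C)(C)C)C4=C[C@@H](O[Al-]4(OCCOC)OCCOC)[C@H]2C(=C)COCc2ccc(OC)cc2)cc1.[Na+] | intermediate (not isolated)
29 | (3S,6S,7R,8R)-4-iodocyclodeca-4,9-dien-6-ol (iodine on C4 cis to C6; C3 and C6 trans across C4=C5), other groups as in 27 | COc1ccc(CO[C@@H]2/C=C(/CO[Si](c3ccccc3)(c3ccccc3)C(C)(C)C)CC[C@H](O[Si](C)(C)C(C)(C)C)/C(I)=C/[C@@H](O)[C@H]2C(=C)COCc2ccc(OC)cc2)cc1 | intermediate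
30 | (3S,6R,7S,8R)-butenolide (C15 carbonyl between C4 and O6), C3 OTBS, C8 OPMB, C12 OPMB, C14 OTBDPS | COc1ccc(CO[C@@H]2/C=C(/CO[Si](c3ccccc3)(c3ccccc3)C(C)(C)C)CC[C@H](O[Si](C)(C)C(C)(C)C)C4=C[C@@H](OC4=O)[C@H]2C(=C)COCc2ccc(OC)cc2)cc1 | intermediate
31 | (3S,6R,7S,8R)-butenolide with free C3 hydroxyl | COc1ccc(CO[C@@H]2/C=C(/CO[Si](c3ccccc3)(c3ccccc3)C(C)(C)C)CC[C@H](O)C4=C[C@@H](OC4=O)[C@H]2C(=C)COCc2ccc(OC)cc2)cc1 | intermediate
32 | (3S,6R,7S,8R)-butenolide C3 isobutyrate | COc1ccc(CO[C@@H]2/C=C(/CO[Si](c3ccccc3)(c3ccccc3)C(C)(C)C)CC[C@H](OC(=O)C(C)C)C4=C[C@@H](OC4=O)[C@H]2C(=C)COCc2ccc(OC)cc2)cc1 | intermediate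
33 | (3S,6R,7S,8R)-C8,C12 diol (butenolide, C3 isobutyrate, C14 OTBDPS) | O[C@@H]1/C=C(/CO[Si](c2ccccc2)(c2ccccc2)C(C)(C)C)CC[C@H](OC(=O)C(C)C)C2=C[C@@H](OC2=O)[C@H]1C(=C)CO | intermediate
34 | C12 aldehyde of 33 (2-substituted acrolein, free C8 hydroxyl) | O[C@@H]1/C=C(/CO[Si](c2ccccc2)(c2ccccc2)C(C)(C)C)CC[C@H](OC(=O)C(C)C)C2=C[C@@H](OC2=O)[C@H]1C(=C)C=O | intermediate (not isolated)
35 | C12 lactol (O8–C12 closed, anomers) | C=C1C(O)O[C@@H]2/C=C(/CO[Si](c3ccccc3)(c3ccccc3)C(C)(C)C)CC[C@H](OC(=O)C(C)C)C3=C[C@@H](OC3=O)[C@@H]12 | intermediate (not isolated)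
36 | (3S,6R,7S,8R)-dilactone, C14 TBDPS ether of the target | C=C1C(=O)O[C@@H]2/C=C(/CO[Si](c3ccccc3)(c3ccccc3)C(C)(C)C)CC[C@H](OC(=O)C(C)C)C3=C[C@@H](OC3=O)[C@@H]12 | intermediate
37 | CNP0322767.4, (3S,6R,7S,8R)-dilactone with C3 isobutyrate and free C14 hydroxyl | C=C1C(=O)O[C@@H]2/C=C(/CO)CC[C@H](OC(=O)C(C)C)C3=C[C@@H](OC3=O)[C@@H]12 | target

## Step count and weak points

Total: 24 steps. Longest linear sequence: 21 steps (5 → 6 → 9 → 10 → 11 → 13 → 14 → 17 → … → 37; steps 3–8 and 10–24).

**Step 17 (key step).** The most likely failure is erosion of the C6 configuration: if the 13-membered ring lets the alkynyl arm sit endo on the envelope, the oxygen at C6 ends trans to the C7 side chain. A second hazard is proton abstraction at a benzylic PMB methylene, since both PMB ethers are allylic benzylic ethers. This is a matter of kinetic acidity and is held back by one equivalent of base at −78 °C. The fallback keeps the disconnection and corrects C6 afterwards. It sets out from 25. The rearrangement is accepted as delivering the C6-epimeric (3S,6R,7R,8R)-cyclodecynol F1. A Mitsunobu reaction (4-nitrobenzoic acid, PPh3, diisopropyl azodicarboxylate, toluene, 0 °C) inverts the propargylic carbinol to the (6S)-4-nitrobenzoate F2. Methanolysis (K2CO3, MeOH) returns to the route at 27.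

**Step 18.** The C4 alkenylalanate carries the C3 silyloxy group in the β-position, so elimination to a C3=C4=C5 allene can compete with iodinolysis; the trans-cycloalkene geometry adds strain to the chelate. The fallback replaces aluminium by silicon. It sets out from 27. Ruthenium-catalysed trans-hydrosilylation ([Cp*Ru(MeCN)3]PF6, BnMe2SiH, CH2Cl2, 0 °C) places silicon on the distal carbon C4 and hydrogen on C5, giving the C4 benzyldimethylsilyl alkene F3 with the same geometry. Iododesilylation with retention (N-iodosuccinimide, hexafluoroisopropanol, 0 °C) returns to the route at 29.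

**Step 16.** Intermolecular etherification (oligomers) and base-induced loss of HCl from the allylic chloride can outrun closure of the 13-membered ring. The fallback reverses the polarity of the closure and sets out from 21:
- Acetylation (Ac2O, pyridine) gives the C13 acetate F4.
- PPTS in MeOH frees C6 to give the hydroxy acetate F5.
- CBr4 and PPh3 give the propargylic bromide F6.
- i-Bu2AlH at −78 °C removes the acetate to give the bromo alcohol F7.
- The C13 alkoxide (NaH, THF, high dilution) closes the ring onto the propargylic bromide, returning to the route at 25.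

**Step 10.** With a β,β-disubstituted enal the facial discrimination by the catalyst may be low, or addition may be slow enough for background reaction to take over. The fallback sets the centre by reduction instead of addition and sets out from 14 (with 15). The lithium acetylide of 15 adds without control to give the C8-epimeric alcohols F8. MnO2 gives the cross-conjugated ynone F9. Corey–Bakshi–Shibata reduction with the (R)-2-methyl-oxazaborolidine and catecholborane, with the trisubstituted alkenyl arm as the large group, returns to the route at 17.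

## Further compounds

F1 | step 17 | (3S,6R,7R,8R)-cyclodec-9-en-4-yn-6-ol, C6 epimer of 27 | COc1ccc(CO[C@@H]2/C=C(/CO[Si](c3ccccc3)(c3ccccc3)C(C)(C)C)CC[C@H](O[Si](C)(C)C(C)(C)C)C#C[C@H](O)[C@H]2C(=C)COCc2ccc(OC)cc2)cc1
F2 | step 17 | (3S,6S,7S,8R)-C6 4-nitrobenzoate of 27 | COc1ccc(CO[C@@H]2/C=C(/CO[Si](c3ccccc3)(c3ccccc3)C(C)(C)C)CC[C@H](O[Si](C)(C)C(C)(C)C)C#C[C@@H](OC(=O)c3ccc(cc3)[N+](=O)[O-])[C@H]2C(=C)COCc2ccc(OC)cc2)cc1
F3 | step 18 | (3S,6S,7R,8R)-4-(benzyldimethylsilyl)cyclodeca-4,9-dien-6-ol (silicon on C4 cis to C6) | COc1ccc(CO[C@@H]2/C=C(/CO[Si](c3ccccc3)(c3ccccc3)C(C)(C)C)CC[C@H](O[Si](C)(C)C(C)(C)C)/C([Si](C)(C)Cc3ccccc3)=C/[C@@H](O)[C@H]2C(=C)COCc2ccc(OC)cc2)cc1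
F4 | step 16 | C13 acetate of 21 | COc1ccc(COC/C(COC(C)=O)=C/[C@H](OCc2ccc(OC)cc2)/C=C(/CO[Si](c3ccccc3)(c3ccccc3)C(C)(C)C)CC[C@H](O[Si](C)(C)C(C)(C)C)C#CCO[Si](CC)(CC)CC)cc1
F5 | step 16 | C13 acetate with free C6 hydroxyl | COc1ccc(COC/C(COC(C)=O)=C/[C@H](OCc2ccc(OC)cc2)/C=C(/CO[Si](c3ccccc3)(c3ccccc3)C(C)(C)C)CC[C@H](O[Si](C)(C)C(C)(C)C)C#CCO)cc1
F6 | step 16 | C13 acetate C6 propargylic bromide | COc1ccc(COC/C(COC(C)=O)=C/[C@H](OCc2ccc(OC)cc2)/C=C(/CO[Si](c3ccccc3)(c3ccccc3)C(C)(C)C)CC[C@H](O[Si](C)(C)C(C)(C)C)C#CCBr)cc1
F7 | step 16 | C6 propargylic bromide with free C13 hydroxyl | COc1ccc(COC/C(CO)=C/[C@H](OCc2ccc(OC)cc2)/C=C(/CO[Si](c3ccccc3)(c3ccccc3)C(C)(C)C)CC[C@H](O[Si](C)(C)C(C)(C)C)C#CCBr)cc1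
F8 | step 10 | C8-epimeric mixture of 17 (3S) | COc1ccc(COCC#CC(O)/C=C(/CO[Si](c2ccccc2)(c2ccccc2)C(C)(C)C)CC[C@H](O[Si](C)(C)C(C)(C)C)C#CCO[Si](CC)(CC)CC)cc1
F9 | step 10 | C8 ketone (alkenyl alkynyl ketone, 3S) | COc1ccc(COCC#CC(=O)/C=C(/CO[Si](c2ccccc2)(c2ccccc2)C(C)(C)C)CC[C@H](O[Si](C)(C)C(C)(C)C)C#CCO[Si](CC)(CC)CC)cc1
A1 | alternative 1 | bicyclic ketone from levoglucosenone with isopropenyl and TBS-oxy groups | C1[C@@H]2[C@@H](C(C)=C)[C@H](O[Si](C)(C)C(C)(C)C)C(=O)[C@H](O1)O2
A2 | alternative 1 | all-trans γ-lactone C5–C9 | O=C1O[C@H](CO)[C@@H](C(C)=C)[C@@H]1O[Si](C)(C)C(C)(C)C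
A3 | alternative 2 | 11-membered macrolactone with C6 vinyl and C4 methylene groups | C=C1C(=O)O[C@@H]2/C=C(/CO[Si](CC)(CC)CC)CC[C@H](OC(=O)C(C)C)C(=C)C(=O)O[C@H](C=C)[C@@H]12
A4 | alternative 2 | C14 triethylsilyl ether of the target | C=C1C(=O)O[C@@H]2/C=C(/CO[Si](CC)(CC)CC)CC[C@H](OC(=O)C(C)C)C3=C[C@@H](OC3=O)[C@@H]12
A5 | alternative 3 | C2 diazoketone with C9 phenyl sulfide and C10=C1 methylene | C=C1C(=O)O[C@H](C(Sc2ccccc2)C(=C)CO[Si](C)(C)C(C)(C)C)[C@H]1[C@@H]1OC(=O)C(C(=O)C=[N+]=[N-])=C1
A6 | alternative 3 | ten-membered C3 ketone with C2 phenylthio group | C=C1C(=O)O[C@@H]2/C=C(/CO[Si](C)(C)C(C)(C)C)CC(Sc4ccccc4)C(=O)C3=C[C@@H](OC3=O)[C@@H]12
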